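**Retrosynthetic overview**
1. Target 32 ⇐ phenol sulfation and desilylation ⇐ debenzylation of 29 ⇐ Cu-catalysed opening of spiro-epoxide 12 (benzoxepine half) at its CH2 by Grignard reagent 28 (bicyclooctane half); this closes the (CH2)4 linker.
2. 12 ⇐ ketone 10 ⇐ alkene 8. The oxepane and cyclohexene rings of 8 form together in one electrophile-triggered epoxide-opening/vinylsilane cascade of acyclic 6 (geraniol, Sharpless epoxide).
3. 27 ⇐ keto-styrene 26 by a cationic Prins-type closure (bicyclo[2.2.2]octan-1-ol formed last) ⇐ cyclobutane-opening alkenylation of pinanone 24 with vinylsilane 17 ⇐ (–)-β-pinene, which supplies the six-membered ring and its CH stereocentre.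
4. Ring order: half A, epoxonium (oxepane) then cyclohexene; half B, pinene six-ring, cyclobutane opened, then bicyclo[2.2.2]octane; the arene comes from 4-(benzyloxy)phenol.

Assumption: the presumed biosynthesis is taken as (i) an electrophile-triggered cascade in which an epoxide oxygen closes the oxepane and an olefin opens the epoxonium ion, and (ii) a cationic Prins-type closure of the benzyl-bearing olefinic carbon onto the ring carbon that becomes the bridgehead carbinol; the sulfate is drawn as the free acid.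

Locants used below: 1-benzoxepine (O1, C2 gem-dimethyl, C5a, C6, C7, C9a); bicyclo[2.2.2]octane (C1 carbinol, C2 benzyl-bearing, C3 gem-dimethyl, C4 bridgehead H, C5 quaternary).

**Step 1**
Reactants: 1 geraniol
Product: 3 (2S,3S)-2,3-epoxygeranyl p-toluenesulfonate, via epoxygeraniol 2 (not isolated)
Conditions: Ti(OiPr)4 (5 mol%), L-(+)-DET (7.5 mol%), t-BuOOH, 4 Å MS, CH2Cl2, –20 °C; then P(OMe)3, Et3N, DMAP (cat.), TsCl, –10 °C
Reagents that add atoms: tert-butyl hydroperoxide, CC(C)(C)OO; p-toluenesulfonyl chloride, Cc1ccc(cc1)S(Cl)(=O)=O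
Why: Sharpless asymmetric epoxidation touches only the allylic-alcohol olefin and with L-(+)-tartrate gives the (2S,3S)-epoxide (the future C9a and C5a), which is tosylated in situ.

**Step 2**
Reactants: 4 trimethyl(2-methylallyl)silane; 3 epoxygeranyl tosylate
Product: 6 (E)-vinylsilane epoxy-diene, via lithiated allylsilane 5 (not isolated)
Conditions: 4, s-BuLi, TMEDA, THF, –78 °C; then 3, –78 → –30 °C
Reagents that add atoms: none
Why: γ-selective SN2 alkylation of the α-silylallyl anion at the primary tosylate leaves the trisubstituted epoxide intact and installs the vinylsilane terminator.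

**Step 3**
Reactants: 6 vinylsilane epoxy-diene
Product: 8 (5aS,9aS)-2,2,5a,7-tetramethyl-2,3,4,5,5a,8,9,9a-octahydro-1-benzoxepine, via alkylmercurial 7 (not isolated)
Conditions: Hg(OCOCF3)2 (1.05 equiv), MeNO2, –25 °C; then 3 M NaOH, NaBH4, 0 °C
Reagents that add atoms: none
Why: Proposed new method: Hg(II) adds to the most electron-rich, unhindered trisubstituted olefin, the epoxide oxygen captures the tertiary carbon (six-membered epoxonium ion), the vinylsilane opens the epoxonium at its tertiary carbon anti to oxygen through a chair (trans fusion, C5a methyl anti to C9a-H, stereospecific from the E-derived epoxide) and loses Me3Si+ to fix the 6,7-olefin, and NaBH4 demercurates; closest known types are Hg(II)-induced polyene cyclisation, bromonium- or epoxonium-initiated oxa/carbacyclisation cascades and vinylsilane-terminated cation–olefin cyclisation.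

**Step 4**
Reactants: 8 octahydrobenzoxepine
Product: 10 (5aR,7S,9aS)-2,2,5a,7-tetramethyloctahydro-1-benzoxepin-6(2H)-one, via alkylborane 9 (not isolated)
Conditions: BH3·THF, 0 °C → rt; then NMO, TPAP (5 mol%), 4 Å MS, CH2Cl2; then DBU (cat.), rt
Reagents that add atoms: N-methylmorpholine N-oxide, C[N+]1([O-])CCOCC1
Why: Anti-Markovnikov hydroboration puts boron on C6 and TPAP/NMO oxidation of the organoborane gives the ketone; base equilibration then sets C7 with the methyl equatorial, because the axial epimer suffers a 1,3-diaxial Me/Me contact with the C5a methyl.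

**Step 5**
Reactants: 10 benzoxepinone
Product: 11 (5aS,7S,9aS)-2,2,5a,7-tetramethyl-6-methylidenedecahydro-1-benzoxepine
Conditions: Ph3PCH3Br, KOt-Bu, toluene, 90 °C
Reagents that add atoms: methyltriphenylphosphonium bromide, C[P+](c1ccccc1)(c1ccccc1)c1ccccc1.[Br-]
Why: Wittig methylenation of the hindered ketone; C7 stays in its thermodynamic configuration.

**Step 6**
Reactants: 11 exocyclic alkene
Product: 12 (5aR,6S,7S,9aS)-2,2,5a,7-tetramethyloctahydro-2H-spiro[1-benzoxepine-6,2'-oxirane]
Conditions: mCPBA, NaHCO3, CH2Cl2, 0 °C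
Reagents that add atoms: 3-chloroperoxybenzoic acid, OOC(=O)c1cccc(Cl)c1
Why: Prilezhaev epoxidation from the face anti to the adjacent axial C5a methyl places the oxygen axial and so sets the C6 carbinol configuration.

**Step 7**
Reactants: 13 4-(benzyloxy)phenol
Product: 14 4-(benzyloxy)-2-bromophenol
Conditions: NBS, MeCN, 0 °C
Reagents that add atoms: N-bromosuccinimide, BrN1C(=O)CCC1=O
Why: Electrophilic aromatic bromination ortho to the free phenol, the stronger director, with the para position blocked.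

**Step 8**
Reactants: 14 bromophenol
Product: 15 [4-(benzyloxy)-2-bromophenoxy]triisopropylsilane
Conditions: TIPSCl, imidazole, DMF, rt
Reagents that add atoms: triisopropylsilyl chloride, CC(C)[Si](Cl)(C(C)C)C(C)C
Why: O-silylation; the two phenol oxygens are now differentiated (Bn on the future sulfate oxygen, TIPS on the future free OH).

**Step 9**
Reactants: 15 aryl bromide; 16 vinyltrimethylsilane
Product: 17 (E)-{2-[5-(benzyloxy)-2-(triisopropylsilyloxy)phenyl]ethenyl}trimethylsilane
Conditions: Pd(P(t-Bu)3)2 (3 mol%), Cy2NMe, dioxane, 80 °C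
Reagents that add atoms: none
Why: Heck reaction; β-arylation of the vinylsilane gives the (E)-β-silylstyrene.

**Step 10**
Reactants: 18 (–)-β-pinene; 19 oxirane
Product: 21 3-[(1R,5S)-6,6-dimethylbicyclo[3.1.1]hept-2-en-2-yl]propan-1-ol, via pinenyllithium 20 (not isolated)
Conditions: n-BuLi, TMEDA, hexane, rt → 40 °C; then oxirane, THF, –78 → 0 °C; H2O
Reagents that add atoms: none
Why: Allylic metalation of β-pinene and alkylation of the allyl anion at its exocyclic terminus with oxirane; both stereocentres come from the chiral pool.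

**Step 11**
Reactants: 21 pinenylpropanol
Product: 22 (1R,5S)-2-(3-chloropropyl)-6,6-dimethylbicyclo[3.1.1]hept-2-ene
Conditions: PPh3, CCl4, reflux
Reagents that add atoms: carbon tetrachloride, ClC(Cl)(Cl)Cl
Why: Appel chlorination of the primary alcohol.

**Step 12**
Reactants: 22 chloropropylpinene
Product: 23 (1S,5R)-4-(3-chloropropyl)-6,6-dimethylbicyclo[3.1.1]hept-3-en-2-one
Conditions: t-BuOOH (5 equiv), Rh2(cap)4 (1 mol%), K2CO3, CH2Cl2, rt
Reagents that add atoms: tert-butyl hydroperoxide, CC(C)(C)OO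
Why: Allylic C–H oxidation at the ring CH2 to the enone, as in α-pinene → verbenone.

**Step 13**
Reactants: 23 enone
Product: 24 (1S,4R,5S)-4-(3-chloropropyl)-4,6,6-trimethylbicyclo[3.1.1]heptan-2-one
Conditions: MeMgBr, CuI (10 mol%), THF, –30 °C; H2O
Reagents that add atoms: methylmagnesium bromide, C[Mg]Br
Why: Copper-catalysed conjugate addition; the methyl enters anti to the gem-dimethyl bridge and sets the quaternary centre (future C5 of the bicyclooctane, chain cis to the CMe2 carbon).

**Step 14**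
Reactants: 24 pinanone; 17 β-silylstyrene
Product: 26 (3R,4S)-3-(3-chloropropyl)-3-methyl-4-{(3E)-4-[5-(benzyloxy)-2-(triisopropylsilyloxy)phenyl]-2-methylbut-3-en-2-yl}cyclohexan-1-one, via silyl enol ether 25 (not isolated)
Conditions: TMSOTf (0.3 equiv), CH2Cl2, –60 → –20 °C; then aq. citric acid, THF
Reagents that add atoms: none
Why: Proposed new method: O-silylation of the strained cyclobutyl ketone lets the bond between the α-carbon and the CMe2 carbon heterolyse with strain release to a silyl enol ether and a tertiary (terpinyl-type) cation, which the β-silylstyrene traps at its silyl-bearing carbon (ipso attack, β-silyl benzylic cation) with loss of Me3Si+ that carries the chain; closest known types are Lewis-acid or TMSI cleavage of nopinone, Reetz tert-alkylation, Fleming-type substitution of vinylsilanes and silyl-triflate-catalysed Sakurai reactions; the two ring stereocentres are untouched.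

**Step 15**
Reactants: 26 keto-styrene
Product: 27 (1S,2S,4S,5R)-2-{[5-(benzyloxy)-2-(triisopropylsilyloxy)phenyl]methyl}-5-(3-chloropropyl)-3,3,5-trimethyl-1-(triethylsilyloxy)bicyclo[2.2.2]octane
Conditions: Et3SiH (1.5 equiv), TESOTf (0.2 equiv), 2,6-di-tert-butyl-4-methylpyridine (0.1 equiv), CH2Cl2, –78 → –40 °C
Reagents that add atoms: triethylsilane, CC[SiH](CC)CC
Why: Proposed new method: the silyloxocarbenium ion of the ketone is attacked through a boat by the β-carbon of the electron-rich styrene (Prins-type carbonyl–olefin cyclisation; collapse to olefin metathesis is blocked by Bredt's rule), the o-siloxybenzyl cation is reduced by Et3SiH and the released Et3Si+ carries the chain, the bridgehead carbinol C1 can only form exo, and C2 is set in the transition state in which the arylvinyl terminus points to the ethano bridge, away from the cis chloropropyl group on C5; closest known types are Lewis-acid Prins and carbonyl-ene cyclisations of keto-olefins to bridged tertiary alcohols, silane-terminated Prins reactions and ionic hydrogenation.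

**Step 16**
Reactants: 27 bicyclooctyl chloride; 12 spiro-epoxide
Product: 29 coupled bis-silyl benzyl ether, via Grignard reagent 28 (not isolated)
Conditions: Mg, I2 (cat.), THF, 60 °C; then CuI (10 mol%), 12, THF, –30 → 0 °C; H2O
Reagents that add atoms: none
Why: Grignard formation from the primary chloride and copper-catalysed SN2 opening of the 1,1-disubstituted epoxide at its CH2 complete the four-carbon linker and leave the C6 oxygen (set in step 6) as the axial tertiary alcohol.

**Step 17**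
Reactants: 29 coupled benzyl ether
Product: 30 phenol (5-OH free, 2-OTIPS and bridgehead OTES retained)
Conditions: H2 (1 atm), 10% Pd/C, EtOAc, rt
Reagents that add atoms: none
Why: Hydrogenolysis of the aryl benzyl ether frees only the phenol that is to be sulfated.

**Step 18**
Reactants: 30 phenol
Product: 32 target, 4-hydroxy-3-{[(1S,2S,4S,5R)-1-hydroxy-5-{4-[(5aR,6S,7S,9aS)-6-hydroxy-2,2,5a,7-tetramethyldecahydro-1-benzoxepin-6-yl]butyl}-3,3,5-trimethylbicyclo[2.2.2]octan-2-yl]methyl}phenyl hydrogen sulfate, via silylated aryl sulfate 31 (not isolated)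
Conditions: SO3·pyridine (3 equiv), pyridine, rt; then TBAF, THF, 45 °C; Dowex 50W (H+)
Reagents that add atoms: sulfur trioxide–pyridine complex, [O-]S(=O)(=O)[n+]1ccccc1
Why: O-sulfation of the only free phenol (the hindered tertiary alcohol is inert to SO3·pyridine) followed by fluoride cleavage of the aryl TIPS and bridgehead TES ethers; no stereocentre is touched.

**Compound list**
1 | geraniol, (2E)-3,7-dimethylocta-2,6-dien-1-ol | CC(C)=CCC/C(C)=C/CO | starting material
2 | (2S,3S)-2,3-epoxygeraniol | OC[C@@H]1O[C@@]1(C)CCC=C(C)C | intermediate (not isolated)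
3 | [(2S,3S)-3-methyl-3-(4-methylpent-3-en-1-yl)oxiran-2-yl]methyl 4-methylbenzenesulfonate | Cc1ccc(cc1)S(=O)(=O)OC[C@@H]1O[C@@]1(C)CCC=C(C)C | intermediate
4 | trimethyl(2-methylprop-2-en-1-yl)silane | C[Si](C)(C)CC(C)=C | starting material
5 | [2-methyl-1-(trimethylsilyl)prop-2-en-1-yl]lithium | [Li]C(C(C)=C)[Si](C)(C)C | intermediate (not isolated)
6 | trimethyl{(1E)-2-methyl-4-[(2S,3S)-3-methyl-3-(4-methylpent-3-en-1-yl)oxiran-2-yl]but-1-en-1-yl}silane | C[Si](C)(C)/C=C(\C)CC[C@@H]1O[C@@]1(C)CCC=C(C)C | intermediate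
7 | [(5aS,9aS)-2,2,5a,7-tetramethyl-2,3,4,5,5a,8,9,9a-octahydro-1-benzoxepin-3-yl]mercury trifluoroacetate (C3 not assigned) | CC=1CC[C@@H]2OC(C)(C)C(CC[C@@]2(C)C=1)[Hg]OC(=O)C(F)(F)F | intermediate (not isolated)
8 | (5aS,9aS)-2,2,5a,7-tetramethyl-2,3,4,5,5a,8,9,9a-octahydro-1-benzoxepine (trans-fused) | CC=1CC[C@@H]2OC(C)(C)CCC[C@@]2(C)C=1 | intermediate
9 | 6-boryl adduct of 8 (alkylborane, B and H added to the face anti to the C5a methyl) | C[C@@H]1CC[C@@H]2OC(C)(C)CCC[C@@]2(C)[C@H]1B | intermediate (not isolated)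
10 | (5aR,7S,9aS)-2,2,5a,7-tetramethyloctahydro-1-benzoxepin-6(2H)-one | C[C@H]1CC[C@@H]2OC(C)(C)CCC[C@@]2(C)C1=O | intermediate
11 | (5aS,7S,9aS)-2,2,5a,7-tetramethyl-6-methylidenedecahydro-1-benzoxepine | C[C@H]1CC[C@@H]2OC(C)(C)CCC[C@@]2(C)C1=C | intermediate
12 | (5aR,6S,7S,9aS)-2,2,5a,7-tetramethyloctahydro-2H-spiro[1-benzoxepine-6,2'-oxirane] (epoxide O axial, anti to the C5a methyl) | C[C@H]1CC[C@@H]2OC(C)(C)CCC[C@@]2(C)[C@]1(O3)C3 | intermediate
13 | 4-(benzyloxy)phenol | Oc1ccc(OCc2ccccc2)cc1 | starting material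
14 | 4-(benzyloxy)-2-bromophenol | Oc1ccc(OCc2ccccc2)cc1Br | intermediate
15 | [4-(benzyloxy)-2-bromophenoxy]triisopropylsilane | CC(C)[Si](C(C)C)(C(C)C)Oc1ccc(OCc2ccccc2)cc1Br | intermediate
16 | vinyltrimethylsilane | C=C[Si](C)(C)C | starting material
17 | (E)-{2-[5-(benzyloxy)-2-(triisopropylsilyloxy)phenyl]ethenyl}trimethylsilane | C[Si](C)(C)/C=C/c1cc(OCc2ccccc2)ccc1O[Si](C(C)C)(C(C)C)C(C)C | intermediate
18 | (–)-β-pinene, (1S,5S)-6,6-dimethyl-2-methylidenebicyclo[3.1.1]heptane | C=C1CC[C@H]2C[C@@H]1C2(C)C | starting material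
19 | oxirane | C1CO1 | starting material
20 | {[(1R,5S)-6,6-dimethylbicyclo[3.1.1]hept-2-en-2-yl]methyl}lithium | [Li]CC1=CC[C@H]2C[C@@H]1C2(C)C | intermediate (not isolated)
21 | 3-[(1R,5S)-6,6-dimethylbicyclo[3.1.1]hept-2-en-2-yl]propan-1-ol | OCCCC1=CC[C@H]2C[C@@H]1C2(C)C | intermediate
22 | (1R,5S)-2-(3-chloropropyl)-6,6-dimethylbicyclo[3.1.1]hept-2-ene | ClCCCC1=CC[C@H]2C[C@@H]1C2(C)C | intermediate
23 | (1S,5R)-4-(3-chloropropyl)-6,6-dimethylbicyclo[3.1.1]hept-3-en-2-one | ClCCCC1=CC(=O)[C@H]2C[C@@H]1C2(C)C | intermediate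
24 | (1S,4R,5S)-4-(3-chloropropyl)-4,6,6-trimethylbicyclo[3.1.1]heptan-2-one (4-methyl anti to the CMe2 bridge) | ClCCC[C@]1(C)CC(=O)[C@H]2C[C@@H]1C2(C)C | intermediate
25 | trimethylsilyl enol ether of 26 (enol double bond toward the former bridgehead carbon) | ClCCC[C@]1(C)CC(O[Si](C)(C)C)=CC[C@@H]1C(C)(C)/C=C/c1cc(OCc2ccccc2)ccc1O[Si](C(C)C)(C(C)C)C(C)C | intermediate (not isolated)
26 | (3R,4S)-3-(3-chloropropyl)-3-methyl-4-{(3E)-4-[5-(benzyloxy)-2-(triisopropylsilyloxy)phenyl]-2-methylbut-3-en-2-yl}cyclohexan-1-one | ClCCC[C@]1(C)CC(=O)CC[C@@H]1C(C)(C)/C=C/c1cc(OCc2ccccc2)ccc1O[Si](C(C)C)(C(C)C)C(C)C | intermediate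
27 | (1S,2S,4S,5R)-2-{[5-(benzyloxy)-2-(triisopropylsilyloxy)phenyl]methyl}-5-(3-chloropropyl)-3,3,5-trimethyl-1-(triethylsilyloxy)bicyclo[2.2.2]octane | ClCCC[C@]1(C)C[C@@]2(O[Si](CC)(CC)CC)CC[C@@H]1C(C)(C)[C@@H]2Cc1cc(OCc2ccccc2)ccc1O[Si](C(C)C)(C(C)C)C(C)C | intermediate
28 | Grignard reagent of 27, 3-(bicyclooctan-5-yl)propylmagnesium chloride | Cl[Mg]CCC[C@]1(C)C[C@@]2(O[Si](CC)(CC)CC)CC[C@@H]1C(C)(C)[C@@H]2Cc1cc(OCc2ccccc2)ccc1O[Si](C(C)C)(C(C)C)C(C)C | intermediate (not isolated)
29 | (5aR,6S,7S,9aS)-6-{4-[(1S,2R,4S,5S)-5-{[5-(benzyloxy)-2-(triisopropylsilyloxy)phenyl]methyl}-2,6,6-trimethyl-4-(triethylsilyloxy)bicyclo[2.2.2]octan-2-yl]butyl}-2,2,5a,7-tetramethyldecahydro-1-benzoxepin-6-ol (locants of the bicyclooctane as a substituent; same centres as in 27) | C[C@H]1CC[C@@H]2OC(C)(C)CCC[C@@]2(C)[C@]1(O)CCCC[C@]1(C)C[C@@]2(O[Si](CC)(CC)CC)CC[C@@H]1C(C)(C)[C@@H]2Cc1cc(OCc2ccccc2)ccc1O[Si](C(C)C)(C(C)C)C(C)C | intermediate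
30 | debenzylated 29, the 5-hydroxy-2-(triisopropylsilyloxy)phenyl compound | C[C@H]1CC[C@@H]2OC(C)(C)CCC[C@@]2(C)[C@]1(O)CCCC[C@]1(C)C[C@@]2(O[Si](CC)(CC)CC)CC[C@@H]1C(C)(C)[C@@H]2Cc1cc(O)ccc1O[Si](C(C)C)(C(C)C)C(C)C | intermediate
31 | aryl hydrogen sulfate of 30 (TIPS and TES ethers still present; formed as its pyridinium salt) | C[C@H]1CC[C@@H]2OC(C)(C)CCC[C@@]2(C)[C@]1(O)CCCC[C@]1(C)C[C@@]2(O[Si](CC)(CC)CC)CC[C@@H]1C(C)(C)[C@@H]2Cc1cc(OS(=O)(=O)O)ccc1O[Si](C(C)C)(C(C)C)C(C)C | intermediate (not isolated)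
32 | 4-hydroxy-3-{[(1S,2S,4S,5R)-1-hydroxy-5-{4-[(5aR,6S,7S,9aS)-6-hydroxy-2,2,5a,7-tetramethyldecahydro-1-benzoxepin-6-yl]butyl}-3,3,5-trimethylbicyclo[2.2.2]octan-2-yl]methyl}phenyl hydrogen sulfate | C[C@H]1CC[C@@H]2OC(C)(C)CCC[C@@]2(C)[C@]1(O)CCCC[C@]1(C)C[C@@]2(O)CC[C@@H]1C(C)(C)[C@@H]2Cc1cc(OS(=O)(=O)O)ccc1O | target

**Step count**
Total: 18 steps (each one-pot operation counted once).
Longest linear sequence: 9 steps (18 → 32 through steps 10–18; equally 1 → 32 through steps 1–6 and 16–18).

**Three steps most likely to fail**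

Step 3 (one-pot double cyclisation). Hg(II) may attack the epoxide or the vinylsilane first, or over-react with the ring olefin of 8. The fallback sets out from 6 and returns at 8, and forms the two rings in separate, mechanistically different operations. MeAlCl2 (CH2Cl2, –78 °C) triggers only the epoxide/vinylsilane carbocyclisation and gives (1S,2S)-2,4-dimethyl-2-(4-methylpent-3-en-1-yl)cyclohex-3-en-1-ol F1. The oxepane is then closed by a cobalt-salen hydrogen-atom-transfer Markovnikov hydroalkoxylation of the side-chain olefin (N-fluoro-2,4,6-trimethylpyridinium salt, PhSiH3), which gives 8.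

Step 14 (cyclobutane opening with alkenylation). The hindered tertiary cation may instead lose a proton, undergo a 1,2-hydride shift that erodes the adjacent CH stereocentre, or react too slowly with the bulky vinylsilane. The fallback sets out from 24 and 15 and returns at 26, and replaces the cationic C–C bond formation by a radical one. TMSI followed by water opens 24 to the tertiary iodide (3R,4S)-3-(3-chloropropyl)-4-(2-iodopropan-2-yl)-3-methylcyclohexan-1-one F2. Bromine–lithium exchange on 15 (n-BuLi) and DMF give 5-(benzyloxy)-2-(triisopropylsilyloxy)benzaldehyde F3, and Henry condensation with nitromethane gives the nitrostyrene [4-(benzyloxy)-2-[(E)-2-nitroethenyl]phenoxy]triisopropylsilane F4. Et3B/air then generates the tertiary radical from F2, which adds to F4 and expels NO2 to give 26.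

Step 15 (silane-terminated Prins closure). The silane may reduce the activated ketone before cyclisation, the strained adduct may revert, or C2 may form with poor selectivity. The fallback sets out from 26 and returns at 27, and uses a ketyl radical anion instead of an oxocarbenium ion. SmI2 (THF/HMPA, t-BuOH) effects a 6-exo ketyl–styrene cyclisation to (1S,2S,4S,5R)-2-{[5-(benzyloxy)-2-(triisopropylsilyloxy)phenyl]methyl}-5-(3-chloropropyl)-3,3,5-trimethylbicyclo[2.2.2]octan-1-ol F5, with the same steric preference at C2. TESOTf/2,6-lutidine then silylates F5 to 27.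

**Further compounds**
F1 | step 3 | (1S,2S)-2,4-dimethyl-2-(4-methylpent-3-en-1-yl)cyclohex-3-en-1-ol | CC=1CC[C@H](O)[C@@](C)(CCC=C(C)C)C=1
F2 | step 14 | (3R,4S)-3-(3-chloropropyl)-4-(2-iodopropan-2-yl)-3-methylcyclohexan-1-one | ClCCC[C@]1(C)CC(=O)CC[C@@H]1C(C)(C)I
F3 | step 14 | 5-(benzyloxy)-2-(triisopropylsilyloxy)benzaldehyde | O=Cc1cc(OCc2ccccc2)ccc1O[Si](C(C)C)(C(C)C)C(C)C
F4 | step 14 | [4-(benzyloxy)-2-[(E)-2-nitroethenyl]phenoxy]triisopropylsilane | [O-][N+](=O)/C=C/c1cc(OCc2ccccc2)ccc1O[Si](C(C)C)(C(C)C)C(C)C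
F5 | step 15 | (1S,2S,4S,5R)-2-{[5-(benzyloxy)-2-(triisopropylsilyloxy)phenyl]methyl}-5-(3-chloropropyl)-3,3,5-trimethylbicyclo[2.2.2]octan-1-ol | ClCCC[C@]1(C)C[C@@]2(O)CC[C@@H]1C(C)(C)[C@@H]2Cc1cc(OCc2ccccc2)ccc1O[Si](C(C)C)(C(C)C)C(C)C
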